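The rate constants were chosen freely; the result is computed.

The constants describe a cycle of waits in series, much like time constants added along a line, and the charges say how long that line may take.

all flasks: starting material 0.050 M; free catalyst 1 mol%; time 20 min
- maple: partner 2.00 equiv
- larch: partner 4.00 equiv

    catalyst intermediate C ⇌ free catalyst + product (K1 = 0.11 M, k1 = 0.36 /s)
    released group → by-product carried off (k2 = 0.0067 /s)
    starting material + free catalyst ⇌ catalyst intermediate A (K3 = 39 /M, k3 = 120 /M/s)
    starting material + released group ⇌ idle adduct, settled at all times (K4 = 31 /M)
    catalyst intermediate B → released group + catalyst intermediate C (k5 = 23 /s)
    crystals ⇌ released group, rate k6*(cs6 - [released group]) while solid is left; crystals form when [released group] > cs6 (cs6 = 32 mM, k6 = 0.14 /s)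
    partner + catalyst intermediate A ⇌ catalyst intermediate B (K7 = 17 /M, k7 = 10 /M/s)

- part of the starting material that has reacted at the end, maple
- part of the starting material that has reacted at the end, larch
- what raising the equivalents of partner from its lowest to its highest value here does to the part of the starting material that has reacted (changes below 5 percentage points count as none) (it falls / it rises / no change)

What must the catalyst do? Each unit must turn over 100 times in 1200 s, so maple grants a turnover budget of 12.0 s, and the mean turnover time has to fit inside it.

What does one turnover cost? Take maple's mean [partner] over the run as 0.0750 M: catalyst intermediate C gives up product in about 2.78 s, and catalyst intermediate A catches partner in about 1.33 s, so the fixed time is 4.11 s. On top comes the search of free catalyst for starting material, which I write as s divided by f, where f is the fraction of starting material left.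

What is s? It starts from the bare wait 0.167 s, and in maple each penalty multiplies it: at a mean [product] of 0.0250 M, catalyst held by product costs a factor 1.23; catalyst intermediate A falls back at 3.08 /s, faster than partner takes it at 0.750 /s, which costs a factor 5.11; and I take the mean [released group] as 6.22 mM, the mean rate over the loss constant, since the half-life of free released group, 1.7 min, is short against 20 min, so idle adduct costs a factor 1.19. That gives 1.24 s for s, the search time.

And the mean of s over f? Near full conversion the mean of the inverse of f is ln of the inverse of its final value, which makes the late decay pseudo-first-order, and the rule reads: budget equals fixed time plus s times that logarithm. Maple then leaves 0.177 %, so 99.8 % has reacted. Larch, by the same rule, leaves <0.001 %, so >99.9 % has reacted, and the trend is no change.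

But the tail runs at the end of the curve, not at its mean, doesn't it? Yes: with maple's end values of [product] and [partner] and the adduct penalty left out, s becomes 1.73 s and the remainder 1.06 %, so on this reckoning the choice between mean and end values moves maple's conversion by 0.88 percentage points.

The forecast says 99 % for maple and 99.9 % for larch, no change, with maple's tail “slowed by product inhibition”. The simulation gives 99.0 % and >99.9 %, no change, a change of 0.97 points.

The neighbour of maple with 0.6 mol% of free catalyst keeps the other charges and the time, and neither the fixed time nor the search time contains the catalyst charge, so both carry over while the budget shrinks to 7.20 s. The same rule then leaves 8.36 % of the starting material. That neighbouring flask shows 91.6 % reacted, and at 20.0 min it still holds 8.44 % of its starting material unbound.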